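**Plan**

1. Numbering: ring C1 (carries the side chain), C2 (OAng), C3 (OH), C4 (Me, OH), C5 (C=O), C6 (OAng); side chain C1'(=CH2)–C2'(OAng)–C3'–C4'/C5' (epoxide); Ang = angeloyl.
2. Retrosynthesis: remove the side-chain epoxide oxygen and the three angelates; cut C1'–C2' (alkenyl triflate + aldehyde); take C5=O/C6–O back to a C5–C6 epoxide and then an alkene; finally cut the ring bonds C1–C2 and C3–C4 together.
3. Enabling feature: C2/C3 are a cis-diol (a cis-enediol ether), and C1 and C4 carry on the same ring face a one-carbon branch (C1') and an oxygen. With C5–C6 unsaturated this is the imprint of a 6-methyl-2-pyrone whose O–C(=O) unit bridges C4 and C1, so the carbocycle is a pyrone/enediol [4+2] adduct.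
4. Forward: pyrone ester → asymmetric inverse-demand Diels–Alder closes the carbocycle as a bridged lactone (bicyclic C1/C4/C7/C8/C5/C6/C3 = target C4/C1/C3/C2/C6/C5/C1') → activating ester removed → epoxide → lactone opened to methyl ketone → enol triflate → side chain joined → first angelate → epoxide opened by angelic acid, oxidation, acetal removal, last angelate, side-chain epoxide.
5. Stereochemistry: C1–C4 from the cycloaddition (cis-alkene, endo, lactone bridge; absolute sense from the bis(oxazoline) ligand); C6 by inversion at an epoxide placed by the bicycle; C2' from the chiral ligand on chromium; C4' from the Shi ketone.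

Key step: step 2

Remark: the ligand enantiomer named in step 9 and the ketone enantiomer named in step 16 are assumed to give the stated sense of induction (the antipode is used otherwise), and 2,2-dimethyl-1,3-dioxole is taken as a catalogue chemical.

**Step 1**
Reactants: 1 4,4-dimethoxybutan-2-one; 2 diallyl malonate
Product: 4 allyl 6-methyl-2-oxo-2H-pyran-3-carboxylate, via alkylidene malonate 3 (not isolated)
Conditions: ZnCl2 (cat.), Ac2O, 120 °C
Reagents that add atoms: none
Why: Knoevenagel condensation of the malonate with the acetal carbon gives 3, whose ketone enol lactonises onto the cis ester with loss of allyl alcohol (enol lactonisation), the standard entry to 3-carboalkoxy-2-pyrones.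

**Step 2**
Reactants: 4 allyl 6-methyl-2-oxo-2H-pyran-3-carboxylate; 5 2,2-dimethyl-1,3-dioxole
Product: 6 allyl (1S,4R,7S,8S)-7,8-(isopropylidenedioxy)-1-methyl-3-oxo-2-oxabicyclo[2.2.2]oct-5-ene-4-carboxylate (endo adduct)
Conditions: Cu(OTf)2 (10 mol %), 2,2'-isopropylidenebis(4-tert-butyl-2-oxazoline) (11 mol %, whichever enantiomer gives 6), 4 Å MS, CH2Cl2, −20 °C to rt
Reagents that add atoms: none
Why: The chiral Cu(OTf)2–bis(oxazoline) complex chelates the lactone and ester carbonyls of 4 and lowers its LUMO, so the electron-rich cis-enediol ether 5 adds across the pyrone C3 and C6 termini in a concerted but asynchronous inverse-electron-demand Diels–Alder reaction (bond to the methyl-bearing C6 leading, bond to C3 following), which forms both new ring bonds in one event. The closest known reaction type is the Lewis-acid-catalysed asymmetric inverse-demand Diels–Alder reaction of 3-carboalkoxy-2-pyrones with enol ethers. One ring is closed, the cyclohexene C1–C7–C8–C4–C5=C6 of the adduct (the carbocycle of the target), by an intermolecular [4+2] cycloaddition that is suprafacial on both partners; the pyrone O–C(=O) unit is left as a two-atom bridge over this ring and the dioxolane stays cis-fused. C7 and C8 are cis because the cyclic Z-alkene adds suprafacially, C1 (Me, O) and C4 are tied cis by the lactone bridge, the dioxolane lies anti to that bridge through the endo transition state (dioxole stacked under the diene carbons that become C5=C6), and the absolute sense is set by the tert-butyl group of the ligand, which blocks one face of the chelated pyrone. The step needs endo and facial selectivity, both secured by the rigid square-planar chelate and the low temperature, which also prevents retro-[4+2] loss of CO2; regioselectivity is not at issue because 5 is C2v-symmetric.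

**Step 3**
Reactants: 6 endo adduct
Product: 7 (1S,4R,7S,8S)-7,8-(isopropylidenedioxy)-1-methyl-3-oxo-2-oxabicyclo[2.2.2]oct-5-ene-4-carboxylic acid
Conditions: Pd(PPh3)4 (2 mol %), HCO2H, Et3N, THF, 0 °C to rt
Reagents that add atoms: none
Why: Zerovalent palladium ionises the unhindered primary allyl ester and formate reduces the π-allyl complex to propene (Tsuji–Trost deallylation), while the tertiary bridged allylic lactone is spared because palladium would have to approach the alkene face covered by the dioxolane; the bridgehead malonic half-acid cannot decarboxylate through an enol (Bredt's rule) and no stereocentre is touched.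

**Step 4**
Reactants: 7 bridgehead acid
Product: 10 (1S,4R,7S,8S)-7,8-(isopropylidenedioxy)-1-methyl-2-oxabicyclo[2.2.2]oct-5-en-3-one, via acid chloride 8 (not isolated), via thiohydroxamate ester 9 (not isolated)
Conditions: (COCl)2, DMF (cat.), CH2Cl2, 0 °C; then 2-mercaptopyridine N-oxide sodium salt (C5H4NNaOS), DMAP (cat.), t-BuSH, toluene, hν (tungsten lamp), rt
Reagents that add atoms: none
Why: Barton reductive decarboxylation: the thiohydroxamate ester fragments in light to the bridgehead radical, which needs no planarity and takes hydrogen from t-BuSH, so the C4–H bond is formed with the configuration dictated by the bicycle.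

**Step 5**
Reactants: 10 bicyclic lactone
Product: 11 5,6-epoxide of 10 (oxirane oxygen on the side of the lactone bridge)
Conditions: mCPBA, NaHCO3, CH2Cl2, rt to 40 °C
Reagents that add atoms: mCPBA, O=C(OO)c1cccc(Cl)c1
Why: Prilezhaev epoxidation of the only alkene from the face of the flat lactone bridge, the other face being covered by the endo dioxolane, so the oxirane oxygen should end up cis to the C1–O bond (the future tertiary hydroxyl).

**Step 6**
Reactants: 11 epoxy lactone
Product: 13 1-acetyl-5,6-epoxy-2,3-(isopropylidenedioxy)-4-methylcyclohexan-4-ol (target ring numbering; acetyl group/4-OH/oxirane oxygen on one face; dioxolane oxygens on the other), via lithium hemiketalate 12 (not isolated)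
Conditions: MeLi (1.1 equiv), THF, −78 °C; AcOH quench at −78 °C
Reagents that add atoms: MeLi, [Li]C
Why: Nucleophilic addition of one equivalent of MeLi to the lactone carbonyl stops at the tetrahedral stage 12 at −78 °C, and the cold quench releases the methyl ketone and the tertiary alcohol; the epoxide is inert at this temperature and the α-carbon set in step 2 is not deprotonated.

**Step 7**
Reactants: 13 hydroxy methyl ketone
Product: 15 enol triflate of 13 [C1 bears C(=CH2)OSO2CF3], via dipotassium enolate alkoxide 14 (not isolated)
Conditions: KN(SiMe3)2 (2.2 equiv), THF, −78 °C; then PhNTf2, −78 to −30 °C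
Reagents that add atoms: N-phenylbis(trifluoromethanesulfonimide), O=S(=O)(N(c1ccccc1)S(=O)(=O)C(F)(F)F)C(F)(F)F
Why: Kinetic deprotonation of the methyl group by the hindered amide base (the ring α-hydrogen is flanked by two substituted carbons; the first equivalent of base is taken by the hydroxyl) and O-sulfonylation of the enolate give the terminal enol triflate without touching C1.

**Step 8**
Reactants: 16 4-methylpent-3-en-1-ol
Product: 17 4-methylpent-3-enal
Conditions: Dess–Martin periodinane, NaHCO3, CH2Cl2, 0 °C (used directly)
Reagents that add atoms: none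
Why: Dess–Martin oxidation of the primary alcohol under buffered, base-free conditions should give the β,γ-unsaturated aldehyde without migration of the double bond into conjugation.

**Step 9**
Reactants: 15 enol triflate; 17 4-methylpent-3-enal
Product: 18 (2'S)-allylic alcohol [C1 bears C(=CH2)–CH(OH)–CH2–CH=CMe2; ring as in 13]
Conditions: CrCl2 (4 equiv), NiCl2 (2 mol %), (R)-N-[2-(4-isopropyl-4,5-dihydrooxazol-2-yl)-6-methylphenyl]methanesulfonamide (4.4 equiv), Et3N (4.4 equiv), THF, rt
Reagents that add atoms: none
Why: Nozaki–Hiyama–Kishi reaction: nickel-catalysed, chromium-mediated addition of the alkenyl triflate to the aldehyde alone (epoxide, acetal and free hydroxyl are tolerated) creates the 1,1-disubstituted alkene and the C2' carbinol in one step, whose S configuration is set by the chiral sulfonamide ligand on chromium.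

**Step 10**
Reactants: 19 angelic acid [(Z)-2-methylbut-2-enoic acid]
Product: 20 angelic 2,4,6-trichlorobenzoic anhydride (filtered toluene solution, made in one batch sized for steps 11 and 15 and kept at −20 °C under argon)
Conditions: 2,4,6-trichlorobenzoyl chloride (1.0 equiv), Et3N (1.05 equiv), toluene, rt; filtration from Et3NHCl under argon
Reagents that add atoms: 2,4,6-trichlorobenzoyl chloride, O=C(Cl)c1c(Cl)cc(Cl)cc1Cl
Why: First stage of the Yamaguchi esterification: the triethylammonium carboxylate acylates the hindered aroyl chloride to give the mixed anhydride, whose aroyl carbonyl is shielded by the two ortho chlorines so that an alcohol will later attack the angeloyl carbonyl, and the absence of a nucleophilic catalyst keeps the Z-alkene from isomerising to the tiglate.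

**Step 11**
Reactants: 18 allylic alcohol; 20 angelic 2,4,6-trichlorobenzoic anhydride
Product: 21 2'-O-angelate of 18
Conditions: 20 (1.5 equiv, toluene solution), Et3N (1.5 equiv), toluene, 70 °C
Reagents that add atoms: none
Why: Second stage of the Yamaguchi esterification, run without DMAP: the secondary allylic C2' hydroxyl attacks the unhindered angeloyl carbonyl of 20 while the tertiary C4 hydroxyl stays inert, angelate-to-tiglate isomerisation is avoided, and no stereocentre is affected.

**Step 12**
Reactants: 21 epoxy alcohol; 19 angelic acid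
Product: 22 6,2'-di-O-angeloyl-4,5-diol (C6 angelate trans to the C1 side chain; C5–OH cis to C4–OH; 2,3-acetonide retained)
Conditions: Ti(OiPr)4 (1.5 equiv), 19 (3 equiv), CH2Cl2, rt
Reagents that add atoms: none
Why: Titanium-mediated opening of a 2,3-epoxy alcohol by a carboxylic acid: Ti(OiPr)4 binds the C4 alkoxide and the cis epoxide oxygen, and the carboxylate attacks the distal, less hindered C6 (C5 is neopentyl and deactivated by the adjacent C–O) with inversion, which places the angelate trans to the C1 side chain as in the target and leaves the C5 hydroxyl.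

**Step 13**
Reactants: 22 diol diangelate
Product: 23 5-ketone of 22
Conditions: Dess–Martin periodinane, NaHCO3, CH2Cl2, 0 °C to rt
Reagents that add atoms: none
Why: Dess–Martin oxidation of the secondary C5 alcohol next to the unreactive tertiary alcohol gives the α-hydroxy α'-acyloxy ketone; C6 keeps its configuration, which is also the thermodynamically preferred equatorial one.

**Step 14**
Reactants: 23 acetonide ketone
Product: 24 2,3,4-triol (23 without the isopropylidene group)
Conditions: AcOH–H2O (4:1), 45 °C
Reagents that add atoms: none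
Why: Acid-catalysed hydrolysis of the isopropylidene acetal under mild aqueous acetic acid frees the cis C2/C3 diol while esters, ketone and the two side-chain alkenes persist; no stereocentre is affected.

**Step 15**
Reactants: 24 triol; 20 angelic 2,4,6-trichlorobenzoic anhydride
Product: 25 2,6,2'-tri-O-angelate with the C4'=C5' alkene (deoxy target)
Conditions: 20 (1.1 equiv, toluene solution, slow addition), Et3N (1.2 equiv), toluene, 50 °C
Reagents that add atoms: none
Why: Yamaguchi esterification with one equivalent of the mixed anhydride is expected to select the equatorial C2 hydroxyl over the axial C3 hydroxyl, which is neopentyl (next to quaternary C4), and over the tertiary C4 hydroxyl.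

**Step 16**
Reactants: 25 triangelate
Product: 26 CNP0313777.1 (target)
Conditions: D-fructose-derived ketone catalyst of the Shi epoxidation (0.3 equiv), KHSO5 (as 2KHSO5·KHSO4·K2SO4), NaHCO3, Bu4NHSO4 (cat.), MeCN–aqueous Na2EDTA, 0 °C, pH about 8
Reagents that add atoms: potassium peroxymonosulfate KHSO5, [K+].[O-]S(=O)(=O)OO
Why: Shi epoxidation: the chiral dioxirane should epoxidise the electron-rich trisubstituted side-chain alkene much faster than the 1,1-disubstituted alkene next to the allylic ester or the electron-poor angelate alkenes, and its spiro transition state delivers oxygen to the face that gives the (4'R) epoxide; the near-neutral pH protects the base-sensitive hydroxy ketone.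

**Compound list**

1 | 4,4-dimethoxybutan-2-one | CC(=O)CC(OC)OC | starting material
2 | diallyl malonate | C=CCOC(=O)CC(=O)OCC=C | starting material
3 | diallyl 2-(3-oxobutylidene)malonate | CC(=O)CC=C(C(=O)OCC=C)C(=O)OCC=C | intermediate
4 | allyl 6-methyl-2-oxo-2H-pyran-3-carboxylate | CC1=CC=C(C(=O)OCC=C)C(=O)O1 | intermediate
5 | 2,2-dimethyl-1,3-dioxole | CC1(C)OC=CO1 | starting material
6 | allyl (1S,4R,7S,8S)-7,8-(isopropylidenedioxy)-1-methyl-3-oxo-2-oxabicyclo[2.2.2]oct-5-ene-4-carboxylate (endo: dioxolane on the side of C5=C6) | O=C3[C@@]1(C(=O)OCC=C)[C@@H]2OC(C)(C)O[C@@H]2[C@@](C)(O3)C=C1 | intermediate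
7 | (1S,4R,7S,8S)-7,8-(isopropylidenedioxy)-1-methyl-3-oxo-2-oxabicyclo[2.2.2]oct-5-ene-4-carboxylic acid | O=C3[C@@]1(C(=O)O)[C@@H]2OC(C)(C)O[C@@H]2[C@@](C)(O3)C=C1 | intermediate
8 | 4-carbonyl chloride of 7 | O=C3[C@@]1(C(Cl)=O)[C@@H]2OC(C)(C)O[C@@H]2[C@@](C)(O3)C=C1 | intermediate
9 | 2-thioxopyridin-1(2H)-yl ester of 7 (thiohydroxamate ester) | O=C3[C@@]1(C(=O)ON4C=CC=CC4=S)[C@@H]2OC(C)(C)O[C@@H]2[C@@](C)(O3)C=C1 | intermediate
10 | (1S,4R,7S,8S)-7,8-(isopropylidenedioxy)-1-methyl-2-oxabicyclo[2.2.2]oct-5-en-3-one | O=C3[C@H]1[C@@H]2OC(C)(C)O[C@@H]2[C@@](C)(O3)C=C1 | intermediate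
11 | 5,6-epoxide of 10, oxirane oxygen on the side of the lactone bridge, anti to the dioxolane | O=C3[C@H]1[C@@H]2OC(C)(C)O[C@@H]2[C@@](C)(O3)[C@H]4O[C@H]41 | intermediate
12 | lithium salt of the 3-hydroxy-3-methyl hemiketal formed from 11 (configuration at the hemiketal carbon not defined) | [Li+].CC3([O-])[C@H]1[C@@H]2OC(C)(C)O[C@@H]2[C@@](C)(O3)[C@H]4O[C@H]41 | intermediate
13 | 1-acetyl-5,6-epoxy-2,3-(isopropylidenedioxy)-4-methylcyclohexan-4-ol (acetyl, 4-OH and oxirane O on one face; dioxolane O atoms on the other; C1–C4 as in the target) | CC(=O)[C@H]1[C@@H]2OC(C)(C)O[C@@H]2[C@@](C)(O)[C@H]3O[C@H]31 | intermediate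
14 | dipotassium salt of 13 (terminal enolate of the acetyl group, C4 alkoxide) | [K+].[K+].C=C([O-])[C@H]1[C@@H]2OC(C)(C)O[C@@H]2[C@@](C)([O-])[C@H]3O[C@H]31 | intermediate
15 | enol triflate of 13, C1 substituent C(=CH2)OSO2CF3 | C=C(OS(=O)(=O)C(F)(F)F)[C@H]1[C@@H]2OC(C)(C)O[C@@H]2[C@@](C)(O)[C@H]3O[C@H]31 | intermediate
16 | 4-methylpent-3-en-1-ol | CC(C)=CCCO | starting material
17 | 4-methylpent-3-enal | CC(C)=CCC=O | intermediate
18 | (2'S)-allylic alcohol, C1 substituent C(=CH2)–CH(OH)–CH2–CH=CMe2, ring as in 13 | C=C([C@H]1[C@@H]2OC(C)(C)O[C@@H]2[C@@](C)(O)[C@H]3O[C@H]31)[C@H](CC=C(C)C)O | intermediate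
19 | angelic acid, (Z)-2-methylbut-2-enoic acid | C/C=C(/C)C(=O)O | starting material
20 | angelic 2,4,6-trichlorobenzoic anhydride | C/C=C(/C)C(=O)OC(=O)c1c(Cl)cc(Cl)cc1Cl | intermediate
21 | 2'-O-angelate of 18 | C=C([C@H]1[C@@H]2OC(C)(C)O[C@@H]2[C@@](C)(O)[C@H]3O[C@H]31)[C@H](CC=C(C)C)OC(=O)/C(C)=C\C | intermediate
22 | 6,2'-di-O-angeloyl 4,5-diol, C6–OAng trans to the C1 side chain, C5–OH cis to C4–OH, 2,3-acetonide | C=C([C@H]1[C@@H]2OC(C)(C)O[C@@H]2[C@@](C)(O)[C@@H](O)[C@@H]1OC(=O)/C(C)=C\C)[C@H](CC=C(C)C)OC(=O)/C(C)=C\C | intermediate
23 | 5-ketone of 22 | C=C([C@H]1[C@@H]2OC(C)(C)O[C@@H]2[C@@](C)(O)C(=O)[C@@H]1OC(=O)/C(C)=C\C)[C@H](CC=C(C)C)OC(=O)/C(C)=C\C | intermediate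
24 | 2,3,4-triol, 23 without the isopropylidene group | C=C([C@H]1[C@H](O)[C@H](O)[C@@](C)(O)C(=O)[C@@H]1OC(=O)/C(C)=C\C)[C@H](CC=C(C)C)OC(=O)/C(C)=C\C | intermediate
25 | 2,6,2'-tri-O-angelate with the C4'=C5' alkene (deoxy target) | C=C([C@H]1[C@H](OC(=O)/C(C)=C\C)[C@H](O)[C@@](C)(O)C(=O)[C@@H]1OC(=O)/C(C)=C\C)[C@H](CC=C(C)C)OC(=O)/C(C)=C\C | intermediate
26 | CNP0313777.1: (2S)-1-[(2R)-3,3-dimethyloxiran-2-yl]-3-[(1S,2S,3S,4R,6R)-2,6-bis(angeloyloxy)-3,4-dihydroxy-4-methyl-5-oxocyclohexyl]but-3-en-2-yl angelate | C=C([C@H]1[C@H](OC(=O)/C(C)=C\C)[C@H](O)[C@@](C)(O)C(=O)[C@@H]1OC(=O)/C(C)=C\C)[C@H](C[C@H]1OC1(C)C)OC(=O)/C(C)=C\C | target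

**Step count and risks**

Total steps: 16. Longest linear sequence: 14 steps (steps 1–7, 9 and 11–16); step 8 prepares the side-chain aldehyde and step 10 the acylating agent.

Steps most likely to fail:

Step 2. The methyl group on the pyrone terminus that bonds first may make the cycloaddition sluggish, the Lewis acid may oligomerise the enol acetal, or enantioselectivity may erode. Fallback, setting out from 4 and 5 and returning at 7: the uncatalysed cycloaddition at 12 kbar (CH2Cl2, rt) should give the racemic endo adduct, that is 6 together with ent-6 F1. Deallylation as in step 3 then gives 7 together with ent-7 F2. Classical resolution by crystallisation with 1-phenylethylamine of the appropriate handedness gives the less soluble 1-phenylethylammonium salt of 7 F3, and acidification releases 7. Absolute control then comes from resolution instead of catalysis.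

Step 12. Opening of the hindered epoxide by the bulky carboxylate may be slow, attack at C6 has to pass through a twist-boat-like arrangement so regioselectivity may suffer, and acyl migration to the C5 oxygen may follow. Fallback, setting out from 21 and returning at 23: MgBr2·OEt2 (Et2O, 0 °C) opens the epoxide with the small bromide to give bromohydrin F4 (Br at C6, OH at C5). Dess–Martin oxidation gives α-bromo ketone F5. Displacement with cesium angelate F6 (CsO2C–C(CH3)=CHCH3, from 19 and Cs2CO3, DMF, rt) gives the inverted C6 epimer of 23 F7, which is equilibrated at the ketone α-carbon (DBU, cat.) to the equatorial ester 23. The C6 centre is then set by thermodynamic control instead of stereospecific opening.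

Step 15. Acylation may also occur at the axial C3 hydroxyl, the acyl group may migrate between the cis C2/C3 oxygens under base, and prolonged heating may isomerise angelate to tiglate. Fallback, setting out from 24 and returning at 25: Bu2SnO (MeOH, reflux, then evaporation) converts the cis-diol into the 2,3-O-dibutylstannylene acetal of 24 F8, whose equatorial C2 oxygen is the more nucleophilic one. Treatment with mixed anhydride 20 (toluene, rt) then delivers 25 by activation of the oxygen instead of by reliance on steric rate differences.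

**Further compounds**

F1 | step 2 | ent-6, mirror image of adduct 6 (formed with 6 as the racemate) | O=C3[C@]1(C(=O)OCC=C)[C@H]2OC(C)(C)O[C@H]2[C@](C)(O3)C=C1
F2 | step 2 | ent-7, mirror image of acid 7 | O=C3[C@]1(C(=O)O)[C@H]2OC(C)(C)O[C@H]2[C@](C)(O3)C=C1
F3 | step 2 | 1-phenylethylammonium salt of 7 (one enantiomer of the amine, its stereochemistry not shown) | CC([NH3+])c1ccccc1.O=C3[C@@]1(C(=O)[O-])[C@@H]2OC(C)(C)O[C@@H]2[C@@](C)(O3)C=C1
F4 | step 12 | bromohydrin from 21 (C6–Br trans to the C1 side chain, C5–OH cis to C4–OH) | C=C([C@H]1[C@@H]2OC(C)(C)O[C@@H]2[C@@](C)(O)[C@@H](O)[C@@H]1Br)[C@H](CC=C(C)C)OC(=O)/C(C)=C\C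
F5 | step 12 | α-bromo ketone (5-oxo, 6-bromo) | C=C([C@H]1[C@@H]2OC(C)(C)O[C@@H]2[C@@](C)(O)C(=O)[C@@H]1Br)[C@H](CC=C(C)C)OC(=O)/C(C)=C\C
F6 | step 12 | cesium angelate | [Cs+].C/C=C(/C)C(=O)[O-]
F7 | step 12 | C6 epimer of 23 | C=C([C@H]1[C@@H]2OC(C)(C)O[C@@H]2[C@@](C)(O)C(=O)[C@H]1OC(=O)/C(C)=C\C)[C@H](CC=C(C)C)OC(=O)/C(C)=C\C
F8 | step 15 | 2,3-O-dibutylstannylene acetal of 24 | C=C([C@H]1[C@@H]2O[Sn](CCCC)(CCCC)O[C@@H]2[C@@](C)(O)C(=O)[C@@H]1OC(=O)/C(C)=C\C)[C@H](CC=C(C)C)OC(=O)/C(C)=C\C
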